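**Strategy.** The tetralone is disconnected at the C2–C3 ring bond and at the C4–naphthyl bond. This leads to phenacyl bromide 7, in which C1–C2 is a bromoacetyl group and C3–C4 a vinyl group on the catechol ring, and to naphthylboronic acid 11. In the key step a chiral copper catalyst converts C2, alpha to the C1 ketone, into a radical that closes the cyclohexanone ring by 6-endo attack on C3. The C4 radical so formed, benzylic to the catechol ring, is arylated enantioselectively. Ring, C4–aryl bond and the only stereocentre thus arise in one operation from a ring-open, achiral precursor; hydrogenolysis of three benzyl ethers completes the route.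

Key step: step 9

Assumption: compounds 1 and 8 are taken as commercially available; tetralone numbering is used throughout (C1 carbonyl, C4 stereocentre), and the required configuration at C4 is R.

**Step 1**
Reactants: 1 2,3-bis(benzyloxy)benzaldehyde
Product: 2 2,3-bis(benzyloxy)-6-bromobenzaldehyde
Conditions: NBS, DMF, rt, dark
Reagents that add atoms: N-bromosuccinimide O=C1CCC(=O)N1Br
Why: Electrophilic aromatic bromination should go para to the 3-benzyloxy group (C6), because the 2-benzyloxy group is twisted out of conjugation by its two ortho neighbours, as the corresponding dimethyl ether is known to behave.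

**Step 2**
Reactants: 2 2,3-bis(benzyloxy)-6-bromobenzaldehyde
Product: 3 1-[2,3-bis(benzyloxy)-6-bromophenyl]ethan-1-ol (racemic)
Conditions: MeMgBr, THF, −78 to 0 °C; aq. NH4Cl
Reagents that add atoms: methylmagnesium bromide C[Mg]Br
Why: Grignard 1,2-addition to the aldehyde is faster than bromine–magnesium exchange at low temperature and gives a racemic carbinol whose stereocentre is removed in step 3.

**Step 3**
Reactants: 3 1-[2,3-bis(benzyloxy)-6-bromophenyl]ethan-1-ol
Product: 4 1-[2,3-bis(benzyloxy)-6-bromophenyl]ethan-1-one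
Conditions: Dess–Martin periodinane, CH2Cl2, rt
Reagents that add atoms: none
Why: Dess–Martin oxidation of the secondary benzylic alcohol gives the aryl methyl ketone under neutral conditions that leave the benzyl ethers and the aryl bromide untouched.

**Step 4**
Reactants: 4 1-[2,3-bis(benzyloxy)-6-bromophenyl]ethan-1-one
Product: 5 1-[2,3-bis(benzyloxy)-6-ethenylphenyl]ethan-1-one
Conditions: potassium vinyltrifluoroborate, PdCl2(dppf) (cat.), Cs2CO3, THF/H2O, 80 °C
Reagents that add atoms: potassium vinyltrifluoroborate C=C[B-](F)(F)F.[K+]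
Why: Suzuki–Miyaura vinylation of the aryl bromide tolerates the ortho acetyl group and installs the two carbons that become C3 and C4.

**Step 5**
Reactants: 5 1-[2,3-bis(benzyloxy)-6-ethenylphenyl]ethan-1-one
Product: 7 2-bromo-1-[2,3-bis(benzyloxy)-6-ethenylphenyl]ethan-1-one, via trimethylsilyl enol ether 6 (not isolated)
Conditions: TMSOTf, Et3N, CH2Cl2, 0 °C; then NBS, THF, −78 °C
Reagents that add atoms: N-bromosuccinimide O=C1CCC(=O)N1Br; trimethylsilyl trifluoromethanesulfonate C[Si](C)(C)OS(=O)(=O)C(F)(F)F (silicon is carried in 6 only)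
Why: Soft enolisation to the silyl enol ether followed by electrophilic α-bromination with NBS should place bromine on C2 only, because the enol ether is far more nucleophilic than the styrene or the arene.

**Step 6**
Reactants: 8 5-methoxynaphthalen-1-ol
Product: 9 4-bromo-5-methoxynaphthalen-1-ol
Conditions: NBS (1.0 equiv), MeCN, −20 to 0 °C
Reagents that add atoms: N-bromosuccinimide O=C1CCC(=O)N1Br
Why: Electrophilic aromatic bromination in acetonitrile without amine additives should favour the position para to the hydroxyl group, the stronger of the two oxygen donors.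

**Step 7**
Reactants: 9 4-bromo-5-methoxynaphthalen-1-ol
Product: 10 1-(benzyloxy)-4-bromo-5-methoxynaphthalene
Conditions: BnBr, K2CO3, DMF, rt
Reagents that add atoms: benzyl bromide BrCc1ccccc1
Why: Williamson etherification protects the naphthol as a benzyl ether that can later be removed by hydrogenolysis without touching the methyl ether.

**Step 8**
Reactants: 10 1-(benzyloxy)-4-bromo-5-methoxynaphthalene
Product: 11 [4-(benzyloxy)-8-methoxynaphthalen-1-yl]boronic acid
Conditions: B2(OH)4, Pd(OAc)2 (cat.), XPhos, KOAc, EtOH, 80 °C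
Reagents that add atoms: tetrahydroxydiboron OB(O)B(O)O
Why: Palladium-catalysed Miyaura-type borylation with tetrahydroxydiboron converts the electron-rich, peri-substituted aryl bromide directly into the boronic acid needed for transmetalation to copper.

**Step 9**
Reactants: 7 2-bromo-1-[2,3-bis(benzyloxy)-6-ethenylphenyl]ethan-1-one; 11 [4-(benzyloxy)-8-methoxynaphthalen-1-yl]boronic acid
Product: 12 (4R)-7,8-bis(benzyloxy)-4-[4-(benzyloxy)-8-methoxynaphthalen-1-yl]-3,4-dihydronaphthalen-1(2H)-one
Conditions: Cu(MeCN)4PF6 (10 mol %), gem-dibenzyl Ph-BOX ligand (12 mol %, the antipode that gives R-12), 11 (1.5 equiv), Li2CO3, H2O (2 equiv), CH2Cl2/DMF, 0 °C to rt, slow addition of 7, argon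
Reagents that add atoms: none
Why: Proposed new method: a monovalent copper–aryl complex, formed from 11 by base-assisted transmetalation on the chiral bis(oxazoline) copper catalyst, abstracts bromine from 7 to give the α-keto radical at C2 and a divalent copper–aryl species; the radical adds to the terminal vinyl carbon C3, and the resulting C4 benzylic radical is captured by the divalent copper–aryl complex and released by reductive elimination from trivalent copper, which forms the C4–naphthyl bond and returns monovalent copper. The closest known reaction types are the copper-catalysed enantioselective radical-relay carboarylation of vinylarenes with arylboronic acids, the copper-catalysed enantioconvergent arylation of secondary benzylic halides, and racemic 6-endo cyclisations of α-carbonyl radicals onto styrenes; what is new is their combination in a two-component, ring-forming version. The cyclohexanone ring is closed in the 6-endo-trig mode through the C2–C3 bond. The C4 stereocentre is set in the reductive elimination under control of the chiral ligand, since the planar benzylic radical carries no other stereochemical information. The step needs 6-endo over 5-exo closure, secured by the carbonyl group lying inside the forming ring and by attack at the unsubstituted styrene terminus that leads to a benzylic radical, and it needs ring closure before arylation of the C2 radical, secured by the intramolecular trap, the low catalyst loading and the slow addition of 7.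

**Step 10**
Reactants: 12 (4R)-7,8-bis(benzyloxy)-4-[4-(benzyloxy)-8-methoxynaphthalen-1-yl]-3,4-dihydronaphthalen-1(2H)-one
Product: 13 (4R)-7,8-dihydroxy-4-(4-hydroxy-8-methoxynaphthalen-1-yl)-3,4-dihydronaphthalen-1(2H)-one
Conditions: H2 (1 atm), Pd/C (10 wt %), EtOAc/MeOH, rt, work-up under argon
Reagents that add atoms: none
Why: Hydrogenolysis of the three benzyl ethers over palladium under neutral conditions should release the catechol and the naphthol while the aryl ketone, the methyl ether and the C4 stereocentre stay untouched.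

**Compound list**

1 | 2,3-bis(benzyloxy)benzaldehyde | O=Cc1cccc(OCc2ccccc2)c1OCc1ccccc1 | starting material
2 | 2,3-bis(benzyloxy)-6-bromobenzaldehyde | O=Cc1c(Br)ccc(OCc2ccccc2)c1OCc1ccccc1 | intermediate
3 | 1-[2,3-bis(benzyloxy)-6-bromophenyl]ethan-1-ol (racemic) | CC(O)c1c(Br)ccc(OCc2ccccc2)c1OCc1ccccc1 | intermediate
4 | 1-[2,3-bis(benzyloxy)-6-bromophenyl]ethan-1-one | CC(=O)c1c(Br)ccc(OCc2ccccc2)c1OCc1ccccc1 | intermediate
5 | 1-[2,3-bis(benzyloxy)-6-ethenylphenyl]ethan-1-one | CC(=O)c1c(C=C)ccc(OCc2ccccc2)c1OCc1ccccc1 | intermediate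
6 | {[1-(2,3-bis(benzyloxy)-6-ethenylphenyl)ethenyl]oxy}trimethylsilane (trimethylsilyl enol ether, not isolated) | C=C(O[Si](C)(C)C)c1c(C=C)ccc(OCc2ccccc2)c1OCc1ccccc1 | intermediate
7 | 2-bromo-1-[2,3-bis(benzyloxy)-6-ethenylphenyl]ethan-1-one | O=C(CBr)c1c(C=C)ccc(OCc2ccccc2)c1OCc1ccccc1 | intermediate
8 | 5-methoxynaphthalen-1-ol | COc1cccc2c(O)cccc12 | starting material
9 | 4-bromo-5-methoxynaphthalen-1-ol | COc1cccc2c(O)ccc(Br)c12 | intermediate
10 | 1-(benzyloxy)-4-bromo-5-methoxynaphthalene | COc1cccc2c(OCc3ccccc3)ccc(Br)c12 | intermediate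
11 | [4-(benzyloxy)-8-methoxynaphthalen-1-yl]boronic acid | COc1cccc2c(OCc3ccccc3)ccc(B(O)O)c12 | intermediate
12 | (4R)-7,8-bis(benzyloxy)-4-[4-(benzyloxy)-8-methoxynaphthalen-1-yl]-3,4-dihydronaphthalen-1(2H)-one | COc1cccc2c(OCc3ccccc3)ccc([C@H]4CCC(=O)c5c4ccc(OCc4ccccc4)c5OCc4ccccc4)c12 | intermediate
13 | (4R)-7,8-dihydroxy-4-(4-hydroxy-8-methoxynaphthalen-1-yl)-3,4-dihydronaphthalen-1(2H)-one | COc1cccc2c(O)ccc([C@H]3CCC(=O)c4c3ccc(O)c4O)c12 | target

**Total step count:** 10.
**Longest linear sequence:** 7 steps (steps 1, 2, 3, 4, 5, 9, 10).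

**Steps most likely to fail**

1. Step 9 (Proposed new method). What may go wrong:
   - arylation of the C2 radical at copper before it cyclises;
   - loss of the C4 radical by oxidation and aromatisation to a naphthol;
   - slow transmetalation or reductive elimination with the peri-methoxy naphthyl group;
   - weak facial control in the bond-forming event.

   The fallback uses known chemistry only, sets out from 2 and 10 and comes back at 12. The stereocentre is set first and the same ring bond is then closed by an ionic step. Oxidative esterification of 2 (I2, KOH, MeOH, 0 °C) should give methyl 2,3-bis(benzyloxy)-6-bromobenzoate F1. Suzuki–Miyaura vinylation of 10 (potassium vinyltrifluoroborate, PdCl2(dppf), Cs2CO3) should give 1-(benzyloxy)-4-ethenyl-5-methoxynaphthalene F2. Enantioselective copper/palladium-catalysed arylboration of F2 with F1 and B2pin2 (CuCl, chiral ligand, Pd(OAc)2, RuPhos, NaOtBu, THF) should give methyl 2,3-bis(benzyloxy)-6-[(1R)-1-[4-(benzyloxy)-8-methoxynaphthalen-1-yl]-2-(4,4,5,5-tetramethyl-1,3,2-dioxaborolan-2-yl)ethyl]benzoate F3. Oxidation (NaBO3·4H2O, THF/H2O) with lactonisation should give (4R)-7,8-bis(benzyloxy)-4-[4-(benzyloxy)-8-methoxynaphthalen-1-yl]-3,4-dihydro-1H-isochromen-1-one F4. MeLi (1 equiv, THF, −78 °C) should open the lactone to 1-[2,3-bis(benzyloxy)-6-[(1R)-1-[4-(benzyloxy)-8-methoxynaphthalen-1-yl]-2-hydroxyethyl]phenyl]ethan-1-one F5, which may sit in equilibrium with its lactol. Appel-type iodination (I2, PPh3, imidazole) should give 1-[2,3-bis(benzyloxy)-6-[(1R)-1-[4-(benzyloxy)-8-methoxynaphthalen-1-yl]-2-iodoethyl]phenyl]ethan-1-one F6. LiN(SiMe3)2 (THF, −78 to 0 °C) should then close the C2–C3 bond by intramolecular enolate alkylation and deliver 12.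

2. Step 6. What may go wrong: poor regioselectivity of the bromination (attack ortho to the hydroxyl group or on the methoxy-bearing ring) and over-bromination. The fallback sets out from 8 and comes back at 11; it fixes the para position through the oxidation state instead of through an electrophilic substitution. Oxidation of 8 with PhI(OCOCF3)2 in aqueous MeCN should give 5-methoxynaphthalene-1,4-dione F7. Reduction with Na2S2O4 should give 5-methoxynaphthalene-1,4-diol F8. Monobenzylation (BnBr, 1 equiv, K2CO3, acetone) should occur at the hydroxyl group remote from the methoxy group, since the peri hydroxyl is hydrogen-bonded and hindered, to give 4-(benzyloxy)-8-methoxynaphthalen-1-ol F9. Triflation (Tf2O, pyridine) should give 4-(benzyloxy)-8-methoxynaphthalen-1-yl trifluoromethanesulfonate F10, and palladium-catalysed borylation (B2(OH)4, Pd(OAc)2, XPhos, KOAc, EtOH) returns 11.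

3. Step 5. What may go wrong: loss of chemoselectivity in the bromination (attack on the vinyl group or the arene, or double bromination at C2). The fallback sets out from 2 and comes back at 7; it builds the bromoacetyl group from the aldehyde instead of brominating a ketone. Suzuki–Miyaura vinylation of 2 (potassium vinyltrifluoroborate, PdCl2(dppf), Cs2CO3) should give 2,3-bis(benzyloxy)-6-ethenylbenzaldehyde F11. Addition of bromomethyllithium generated in situ (CH2Br2, n-BuLi, THF, −78 °C, acetic acid quench at −78 °C) should give 2-bromo-1-[2,3-bis(benzyloxy)-6-ethenylphenyl]ethan-1-ol F12. Dess–Martin oxidation returns 7.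

**Further compounds**

F1 | step 9 | methyl 2,3-bis(benzyloxy)-6-bromobenzoate | COC(=O)c1c(Br)ccc(OCc2ccccc2)c1OCc1ccccc1
F2 | step 9 | 1-(benzyloxy)-4-ethenyl-5-methoxynaphthalene | COc1cccc2c(OCc3ccccc3)ccc(C=C)c12
F3 | step 9 | methyl 2,3-bis(benzyloxy)-6-[(1R)-1-[4-(benzyloxy)-8-methoxynaphthalen-1-yl]-2-(4,4,5,5-tetramethyl-1,3,2-dioxaborolan-2-yl)ethyl]benzoate | COc1cccc2c(OCc3ccccc3)ccc([C@@H](CB3OC(C)(C)C(C)(C)O3)c3ccc(OCc4ccccc4)c(OCc4ccccc4)c3C(=O)OC)c12
F4 | step 9 | (4R)-7,8-bis(benzyloxy)-4-[4-(benzyloxy)-8-methoxynaphthalen-1-yl]-3,4-dihydro-1H-isochromen-1-one | COc1cccc2c(OCc3ccccc3)ccc([C@H]4COC(=O)c5c4ccc(OCc4ccccc4)c5OCc4ccccc4)c12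
F5 | step 9 | 1-[2,3-bis(benzyloxy)-6-[(1R)-1-[4-(benzyloxy)-8-methoxynaphthalen-1-yl]-2-hydroxyethyl]phenyl]ethan-1-one | COc1cccc2c(OCc3ccccc3)ccc([C@@H](CO)c3ccc(OCc4ccccc4)c(OCc4ccccc4)c3C(C)=O)c12
F6 | step 9 | 1-[2,3-bis(benzyloxy)-6-[(1R)-1-[4-(benzyloxy)-8-methoxynaphthalen-1-yl]-2-iodoethyl]phenyl]ethan-1-one | COc1cccc2c(OCc3ccccc3)ccc([C@@H](CI)c3ccc(OCc4ccccc4)c(OCc4ccccc4)c3C(C)=O)c12
F7 | step 6 | 5-methoxynaphthalene-1,4-dione | COc1cccc2C(=O)C=CC(=O)c12
F8 | step 6 | 5-methoxynaphthalene-1,4-diol | COc1cccc2c(O)ccc(O)c12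
F9 | step 6 | 4-(benzyloxy)-8-methoxynaphthalen-1-ol | COc1cccc2c(OCc3ccccc3)ccc(O)c12
F10 | step 6 | 4-(benzyloxy)-8-methoxynaphthalen-1-yl trifluoromethanesulfonate | COc1cccc2c(OCc3ccccc3)ccc(OS(=O)(=O)C(F)(F)F)c12
F11 | step 5 | 2,3-bis(benzyloxy)-6-ethenylbenzaldehyde | O=Cc1c(C=C)ccc(OCc2ccccc2)c1OCc1ccccc1
F12 | step 5 | 2-bromo-1-[2,3-bis(benzyloxy)-6-ethenylphenyl]ethan-1-ol | OC(CBr)c1c(C=C)ccc(OCc2ccccc2)c1OCc1ccccc1
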